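The route rests on cutting the C4–C5 bond of the unbranched C1–C18 chain. The para-oxygenated benzene ring with C1–C4 then maps onto 4-(4-hydroxyphenyl)butan-2-one, and C5–C18 onto tetradecanal. The feature exploited is the C5 carbonyl carbon and its 1,3-distance from C3. C5 enters as the aldehyde electrophile, while a temporary carbonyl at C3 makes C4 nucleophilic. One directed aldol addition thus joins all 24 carbons and delivers two chemically distinct oxygen functions: a C3 carbonyl to be erased and a C5 alcohol to be oxidised. The precursor is the O-silylated arylbutanone, enolised at its methyl group. Afterwards a tosylhydrazone reduction removes the C3 oxygen, oxidation installs the C5 ketone, and the phenol is released.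

Key step: step 2

Remark: chain carbons are numbered from the benzylic CH2 (C1) through the carbonyl carbon (C5) to the terminal CH3 (C18). The target has no stereocentre, so the C5 carbinols are carried as racemates and the C=N geometry of the hydrazone is left open; both elements vanish before the end.

Step 1
Reactants: 1 4-(4-hydroxyphenyl)butan-2-one; 2 tert-butyldimethylsilyl chloride
Product: 3 4-[4-(tert-butyldimethylsilyloxy)phenyl]butan-2-one
Conditions: TBSCl, imidazole, DMF, rt
Reagents that add atoms: tert-butyldimethylsilyl chloride (2), CC(C)(C)[Si](C)(C)Cl
Why: Imidazole-promoted O-silylation of the phenol, the only acidic OH, proceeds through an N-silylimidazolium species, leaves the ketone untouched and removes the proton that would otherwise consume base in step 2.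

Step 2
Reactants: 3 4-[4-(tert-butyldimethylsilyloxy)phenyl]butan-2-one; 4 tetradecanal
Product: 7 rac-1-[4-(tert-butyldimethylsilyloxy)phenyl]-5-hydroxyoctadecan-3-one, via lithium enolate 5 (not isolated), via lithium aldolate 6 (not isolated)
Conditions: LiN(i-Pr)2 (from n-BuLi, i-Pr2NH), THF, −78 °C, slow addition of 3; then 4 (dilute in THF), −78 °C; AcOH, −78 °C
Reagents that add atoms: none
Why: Dropwise addition of 3 to a slight excess of the bulky amide at −78 °C irreversibly removes a proton from the open CH3 terminus (future C4) rather than from the CH2 on the aryl side of the carbonyl (future C2), and the resulting terminal enolate 5 attacks the formyl carbon of 4 (future C5) in a lithium-bridged, chair-like six-centre array (Zimmerman–Traxler model) to give aldolate 6. The closest known reaction type is the directed cross-aldol addition of preformed 4-arylbutan-2-one enolates to linear alkanals, the standard entry to gingerol-type beta-hydroxy ketones. One skeletal bond (C4–C5) is made and no ring is closed. C5 is the only new stereocentre; both partners are achiral and nothing biases the aldehyde faces, so 7 should form as a racemate, which is of no consequence because C5 returns to sp2 in step 5. The step needs site selectivity in the enolisation and cross- over self-addition: the former is secured by the steric contrast between CH3 and CH2 under kinetic control with base always in excess, the latter by complete enolate formation before 4 enters, by the silyl cap that removes the phenol proton, and by carbonyl addition outrunning proton transfer at −78 °C. Acetic acid added at −78 °C protonates 6 before retro-aldol cleavage, enolate scrambling or loss of water can set in.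

Step 3
Reactants: 7 rac-1-[4-(tert-butyldimethylsilyloxy)phenyl]-5-hydroxyoctadecan-3-one; 8 p-toluenesulfonohydrazide
Product: 9 rac-N'-{1-[4-(tert-butyldimethylsilyloxy)phenyl]-5-hydroxyoctadecan-3-ylidene}-4-methylbenzenesulfonohydrazide (C=N isomer mixture)
Conditions: TsNHNH2, THF–MeOH, rt
Reagents that add atoms: p-toluenesulfonohydrazide (8), Cc1ccc(cc1)S(=O)(=O)NN
Why: Tosylhydrazone formation from an unhindered dialkyl ketone and the alpha-effect nucleophile should run at room temperature without added acid, which keeps the beta-hydroxy ketone from dehydrating or cleaving and leaves the carbinol and aryl silyl ether untouched.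

Step 4
Reactants: 9 rac-N'-{1-[4-(tert-butyldimethylsilyloxy)phenyl]-5-hydroxyoctadecan-3-ylidene}-4-methylbenzenesulfonohydrazide
Product: 12 rac-1-[4-(tert-butyldimethylsilyloxy)phenyl]octadecan-5-ol, via bisborylated tosylhydrazine 10 (not isolated), via C3 alkyl diazene 11 (not isolated)
Conditions: catecholborane (3 equiv), CHCl3, −10 to 0 °C; then NaOAc·3H2O, reflux
Reagents that add atoms: none
Why: In this Caglioti-type tosylhydrazone reduction, catecholborane first caps the C5 hydroxyl as a borate and then delivers hydride to the C=N carbon to give 10, acetate-induced loss of p-toluenesulfinate gives diazene 11, and 11 extrudes N2 with hydrogen transfer to C3, all in a near-neutral medium that should spare the carbinol and silyl ether.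

Step 5
Reactants: 12 rac-1-[4-(tert-butyldimethylsilyloxy)phenyl]octadecan-5-ol
Product: 13 1-[4-(tert-butyldimethylsilyloxy)phenyl]octadecan-5-one
Conditions: Dess–Martin periodinane, CH2Cl2, 0 °C to rt
Reagents that add atoms: none
Why: In the Dess–Martin oxidation the secondary alcohol exchanges onto pentavalent iodine and acetate-assisted removal of the carbinol hydrogen gives the ketone, which erases the C5 stereocentre, while the ring is safe because the phenol is still silylated.

Step 6
Reactants: 13 1-[4-(tert-butyldimethylsilyloxy)phenyl]octadecan-5-one
Product: 14 1-(4-hydroxyphenyl)octadecan-5-one (target)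
Conditions: Bu4NF, AcOH, THF, 0 °C
Reagents that add atoms: none
Why: Fluoride-induced desilylation is driven by the strong Si–F bond and is fast for aryl silyl ethers because phenoxide leaves readily, and the acetic acid buffer protonates the phenoxide at once so that the enolisable ketone sees no strong base.

Compound list
1 | 4-(4-hydroxyphenyl)butan-2-one | CC(=O)CCc1ccc(O)cc1 | starting material
2 | tert-butyldimethylsilyl chloride | CC(C)(C)[Si](C)(C)Cl | starting material
3 | 4-[4-(tert-butyldimethylsilyloxy)phenyl]butan-2-one | CC(=O)CCc1ccc(O[Si](C)(C)C(C)(C)C)cc1 | intermediate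
4 | tetradecanal | CCCCCCCCCCCCCC=O | starting material
5 | lithium 4-[4-(tert-butyldimethylsilyloxy)phenyl]but-1-en-2-olate (terminal enolate, formed in the flask) | [Li+].C=C([O-])CCc1ccc(O[Si](C)(C)C(C)(C)C)cc1 | intermediate
6 | lithium rac-1-[4-(tert-butyldimethylsilyloxy)phenyl]-3-oxooctadecan-5-olate (aldolate, formed in the flask) | [Li+].CCCCCCCCCCCCCC([O-])CC(=O)CCc1ccc(O[Si](C)(C)C(C)(C)C)cc1 | intermediate
7 | rac-1-[4-(tert-butyldimethylsilyloxy)phenyl]-5-hydroxyoctadecan-3-one | CCCCCCCCCCCCCC(O)CC(=O)CCc1ccc(O[Si](C)(C)C(C)(C)C)cc1 | intermediate
8 | p-toluenesulfonohydrazide | Cc1ccc(cc1)S(=O)(=O)NN | starting material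
9 | rac-N'-{1-[4-(tert-butyldimethylsilyloxy)phenyl]-5-hydroxyoctadecan-3-ylidene}-4-methylbenzenesulfonohydrazide (C=N isomer mixture) | CCCCCCCCCCCCCC(O)CC(CCc1ccc(O[Si](C)(C)C(C)(C)C)cc1)=NNS(=O)(=O)c1ccc(C)cc1 | intermediate
10 | C3 N'-tosylhydrazine carrying 1,3,2-benzodioxaborol-2-yl groups on the C5 oxygen and on the C3-bound nitrogen (diastereomer mixture, formed in the flask) | CCCCCCCCCCCCCC(OB1Oc2ccccc2O1)CC(CCc1ccc(O[Si](C)(C)C(C)(C)C)cc1)N(B1Oc2ccccc2O1)NS(=O)(=O)c1ccc(C)cc1 | intermediate
11 | 3-diazenyl-1-[4-(tert-butyldimethylsilyloxy)phenyl]octadecan-5-ol (diastereomer mixture, formed in the flask) | CCCCCCCCCCCCCC(O)CC(CCc1ccc(O[Si](C)(C)C(C)(C)C)cc1)N=N | intermediate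
12 | rac-1-[4-(tert-butyldimethylsilyloxy)phenyl]octadecan-5-ol | CCCCCCCCCCCCCC(O)CCCCc1ccc(O[Si](C)(C)C(C)(C)C)cc1 | intermediate
13 | 1-[4-(tert-butyldimethylsilyloxy)phenyl]octadecan-5-one | CCCCCCCCCCCCCC(=O)CCCCc1ccc(O[Si](C)(C)C(C)(C)C)cc1 | intermediate
14 | 1-(4-hydroxyphenyl)octadecan-5-one | CCCCCCCCCCCCCC(=O)CCCCc1ccc(O)cc1 | target

Total step count: 6. Longest linear sequence: 6 steps (1 to 14).

Steps most likely to fail

Step 2. The risks are:
- incomplete site selectivity in the deprotonation;
- proton transfer from the enolisable aldehyde to the enolate, followed by aldehyde self-condensation;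
- poor solubility of the long-chain aldehyde in the cold;
- reversal of the addition before the quench.

The fallback is a Mukaiyama aldol addition that sets out from 3. Enolate 5 is generated with LiN(i-Pr)2 in the presence of Me3SiCl at −78 °C and trapped as the terminal trimethylsilyl enol ether F1, which can be freed from any internal isomer before use. F1 and 4 are then combined with BF3·OEt2 in CH2Cl2 at −78 °C. There the aldehyde is activated by the Lewis acid, and no base is present that could enolise it or reverse the addition. Aqueous work-up comes back to the route at 7.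

Step 4. The risks are slow hydride transfer to the C=N bond, competing base-induced elimination towards an alkene, and partial loss of the aryl silyl ether during the warm acetate stage. The fallback is a Mozingo reduction that sets out from 7 and bypasses steps 3 and 4. Mild thioketalisation with ethane-1,2-dithiol and Zn(OTf)2 in CH2Cl2 at rt should give the 1,3-dithiolane F2. Hydrogenolysis of both C–S bonds with Raney Ni in ethanol then comes back to the route at 12.

Step 3. The risks are loss of water from the beta-hydroxy ketone during the condensation, followed by intramolecular aza-Michael closure of the unsaturated hydrazone, and retro-aldol cleavage. The fallback installs the hydrazone before the hydroxyl exists and sets out from 3. Condensation of 3 with 8 gives the (E)-tosylhydrazone F3. Two equivalents of n-BuLi in THF at −78 °C form the C,N-dilithio dianion F4, a Shapiro-type dianion in which the sulfonamide anion directs lithiation to the syn methyl group. F4 is kept cold so that it does not collapse to a vinyllithium, and it adds to 4 at −78 °C. An AcOH quench comes back to the route at 9.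

Further compounds
F1 | step 2 | tert-butyl(dimethyl){4-[3-(trimethylsilyloxy)but-3-en-1-yl]phenoxy}silane | C=C(CCc1ccc(O[Si](C)(C)C(C)(C)C)cc1)O[Si](C)(C)C
F2 | step 4 | rac-1-(2-{2-[4-(tert-butyldimethylsilyloxy)phenyl]ethyl}-1,3-dithiolan-2-yl)pentadecan-2-ol | CCCCCCCCCCCCCC(O)CC1(CCc2ccc(O[Si](C)(C)C(C)(C)C)cc2)SCCS1
F3 | step 3 | (E)-N'-{4-[4-(tert-butyldimethylsilyloxy)phenyl]butan-2-ylidene}-4-methylbenzenesulfonohydrazide | C/C(CCc1ccc(O[Si](C)(C)C(C)(C)C)cc1)=N\NS(=O)(=O)c1ccc(C)cc1
F4 | step 3 | dilithium salt of F3, deprotonated at the methyl carbon and at the sulfonamide nitrogen | [Li+].[Li+].[CH2-]/C(CCc1ccc(O[Si](C)(C)C(C)(C)C)cc1)=N\[N-]S(=O)(=O)c1ccc(C)cc1
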